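**Plan**

- Retrosynthesis: ring A is cut at C5–C6 and C8–C8a, giving a 2-hydroxymethylene ketone and a 4-benzyloxyacetoacetate. The side chain is then cut at C3′–C4′ (copper-catalysed sp3–sp3 coupling) and at C2′–C3′ (formaldehyde ene). Locants: C1 CH3, C4 side chain, C6 CO2H, C7/C8 OH; chain C1′–C6′ counted from the ring.
- Enabling feature: ring B is a p-menthane oxygenated as in carvone. Its carbonyl carbon (future C8a) lies between the CH(CH3) carbon (C1) and a CH2 (future C4a) next to the chain-bearing C4. Ring A is a 2-hydroxy-3-alkoxybenzoate, i.e. C6–C7–C8 plus ester of a 4-alkoxyacetoacetate joined to one formyl carbon (C5).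
- Forward: (R)-carvone supplies ring B and the ketone is parked as a carbinol. The isopropenyl group is extended by ene reaction, hydrogenation, iodination and coupling with a Grignard reagent from (S)-3-bromo-2-methylpropanol. The ketone is then regenerated and formylated, ring A is closed last, and saponification and hydrogenolysis finish the route.
- Stereochemistry: C4 is C5 of carvone. C1 is set trans to it by equilibration of the dihydro ketone and then frozen. C1′ comes from a catalyst-controlled iridium hydrogenation. C5′ is bought with the bromo alcohol.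

Key step: step 10

Assumption: compounds 1, 7 and 14 are taken as purchased, and the bicyclic compounds are named with the locants defined above instead of lowest-locant numbering.

**Route**

Step 1
Reactants: 1 (R)-carvone
Product: 2 (2R,5R)-2-methyl-5-(prop-1-en-2-yl)cyclohexan-1-one (trans-dihydrocarvone)
Conditions: L-Selectride (1.1 equiv), THF, −78 °C; MeOH; then NaOMe (0.1 equiv), MeOH, 25 °C
Reagents that add atoms: none
Why: Conjugate (1,4) hydride reduction of the enone gives the enolate, and protonation followed by methoxide equilibration should place the C2 methyl equatorial, trans to the isopropenyl group (thermodynamic control), while C5 of carvone is untouched.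

Step 2
Reactants: 2 (2R,5R)-2-methyl-5-(prop-1-en-2-yl)cyclohexan-1-one
Product: 3 (1S,2R,5R)-2-methyl-5-(prop-1-en-2-yl)cyclohexan-1-ol (OH axial, cis to the methyl group)
Conditions: L-Selectride (1.2 equiv), THF, −78 °C; then H2O
Reagents that add atoms: none
Why: Carbonyl reduction by a bulky borohydride along the equatorial trajectory should give the axial carbinol as one epimer (its configuration is erased again in step 8); masking the ketone this way keeps C2 from epimerising during chain building, avoids a ketal, and lets the alcohol derived from any cis ketone be removed by chromatography.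

Step 3
Reactants: 3 (1S,2R,5R)-2-methyl-5-(prop-1-en-2-yl)cyclohexan-1-ol
Product: 4 (1S,2R,5R)-5-(4-hydroxybut-1-en-2-yl)-2-methylcyclohexan-1-ol
Conditions: (CH2O)n (1.5 equiv), Me2AlCl (3.0 equiv), CH2Cl2, −78 → 0 °C; 1 M HCl work-up
Reagents that add atoms: formaldehyde (from paraformaldehyde), C=O
Why: Lewis-acid-promoted carbonyl-ene reaction in which the CH2O·Me2AlCl complex is attacked by the terminal carbon of the 1,1-disubstituted alkene with transfer of a methyl hydrogen; the product alkoxide loses methane so that no acid remains to isomerise the new alkene, the ring hydroxyl is carried as its aluminium alkoxide (hence the third equivalent), and no stereocentre is formed.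

Step 4
Reactants: 4 (1S,2R,5R)-5-(4-hydroxybut-1-en-2-yl)-2-methylcyclohexan-1-ol
Product: 5 (1S,2R,5R)-5-[(2S)-4-hydroxybutan-2-yl]-2-methylcyclohexan-1-ol
Conditions: [Ir(cod)(L*)]BArF (2 mol %; L* = phosphinite–oxazoline N,P ligand, the antipode that adds H2 to the Re face of the ring-bound alkene carbon, fixed beforehand in a two-run screen), H2 (1 bar), CH2Cl2, 0 → 25 °C
Reagents that add atoms: none
Why: Iridium–N,P-catalysed asymmetric hydrogenation of a terminal 1,1-disubstituted alkene, in which the nearly symmetric ring exerts little bias so that the chiral ligand, distinguishing the branched ring carbon from the CH2CH2OH arm, should decide the face and set C1′ as S, with low pressure limiting isomerisation to the trisubstituted alkene.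

Step 5
Reactants: 5 (1S,2R,5R)-5-[(2S)-4-hydroxybutan-2-yl]-2-methylcyclohexan-1-ol
Product: 6 (1S,2R,5R)-5-[(2S)-4-iodobutan-2-yl]-2-methylcyclohexan-1-ol
Conditions: PPh3 (1.1 equiv), I2 (1.1 equiv), imidazole (1.5 equiv), CH2Cl2, 0 °C
Reagents that add atoms: iodine, II
Why: Appel-type iodination proceeds by SN2 displacement on the alkoxyphosphonium ion and should be far faster at the primary carbinol than at the axial secondary one flanked by the methyl group.

Step 6
Reactants: 7 (2S)-3-bromo-2-methylpropan-1-ol
Product: 8 {[(2S)-3-bromo-2-methylpropoxy]methyl}benzene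
Conditions: BnOC(=NH)CCl3 (1.3 equiv), TfOH (5 mol %), CH2Cl2/cyclohexane, 0 → 25 °C
Reagents that add atoms: benzyl 2,2,2-trichloroacetimidate, N=C(OCc1ccccc1)C(Cl)(Cl)Cl
Why: Acid-catalysed O-benzylation with the trichloroacetimidate avoids the alkoxide that would close to 3-methyloxetane and does not involve the stereocentre.

Step 7
Reactants: 6 (1S,2R,5R)-5-[(2S)-4-iodobutan-2-yl]-2-methylcyclohexan-1-ol; 8 {[(2S)-3-bromo-2-methylpropoxy]methyl}benzene
Product: 10 (1S,2R,5R)-5-[(2S,6R)-7-(benzyloxy)-6-methylheptan-2-yl]-2-methylcyclohexan-1-ol, via Grignard reagent 9 (not isolated)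
Conditions: 8, Mg, THF, 40 °C (gives 9, 2.4 equiv); then 6, Li2CuCl4 (5 mol %), THF, −30 → 0 °C; 1 M HCl work-up
Reagents that add atoms: none
Why: Copper-catalysed (Kochi-type) sp3–sp3 cross-coupling of a primary alkyl iodide with a primary alkylmagnesium bromide forms C3′–C4′; one equivalent of 9 is spent on the ring hydroxyl, whose magnesium alkoxide is inert, and neither C1′ nor C5′ (brought in with 7) sits next to a reacting centre.

Step 8
Reactants: 10 (1S,2R,5R)-5-[(2S,6R)-7-(benzyloxy)-6-methylheptan-2-yl]-2-methylcyclohexan-1-ol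
Product: 11 (2R,5R)-5-[(2S,6R)-7-(benzyloxy)-6-methylheptan-2-yl]-2-methylcyclohexan-1-one
Conditions: Dess–Martin periodinane (1.3 equiv), CH2Cl2, 25 °C
Reagents that add atoms: none
Why: Dess–Martin oxidation of the axial secondary alcohol is fast and essentially neutral, so the ketone should be regenerated without enolisation and the trans C2 methyl fixed in step 1 retained.

Step 9
Reactants: 11 (2R,5R)-5-[(2S,6R)-7-(benzyloxy)-6-methylheptan-2-yl]-2-methylcyclohexan-1-one
Product: 13 (2Z,3S,6R)-3-[(2S,6R)-7-(benzyloxy)-6-methylheptan-2-yl]-2-(hydroxymethylidene)-6-methylcyclohexan-1-one, via lithium enolate 12 (not isolated)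
Conditions: LDA (1.1 equiv), THF, −78 °C; CF3CH2OCHO (1.5 equiv), −78 → 0 °C; 1 M HCl
Reagents that add atoms: 2,2,2-trifluoroethyl formate, O=COCC(F)(F)F
Why: Crossed Claisen formylation of the kinetic enolate, in which LDA removes a proton from the CH2 side only and the activated formate C-formylates it; the product rests as the chelated β-keto aldehyde enolate, so the methyl-bearing α-carbon is never enolised and the Z-hydroxymethylene ketone should result on acidification.

Step 10
Reactants: 13 (2Z,3S,6R)-3-[(2S,6R)-7-(benzyloxy)-6-methylheptan-2-yl]-2-(hydroxymethylidene)-6-methylcyclohexan-1-one; 14 ethyl 4-(benzyloxy)-3-oxobutanoate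
Product: 16 ethyl (1R,4S)-8-(benzyloxy)-4-[(2S,6R)-7-(benzyloxy)-6-methylheptan-2-yl]-7-hydroxy-1-methyl-1,2,3,4-tetrahydronaphthalene-6-carboxylate, via Knoevenagel adduct 15 (not isolated)
Conditions: 14 (1.2 equiv), piperidine (20 mol %), AcOH (20 mol %), EtOH, 25 → 50 °C; then NaOEt (2.5 equiv), EtOH, 78 °C; 1 M HCl
Reagents that add atoms: none
Why: Amine–acid catalysis converts the chelated formyl group into an iminium/enaminone that is attacked by C-2 of 14, the only doubly activated methylene, in a Knoevenagel condensation that forges C5–C6 and gives 15; ethoxide then enolises the C7 ketone toward the benzyloxy-bearing C8, which adds to the ring ketone (C8–C8a), and loss of water followed by tautomerisation of the cyclohexadienone should deliver the phenol without an oxidant. The closest known reaction type is the classical condensation of 2-hydroxymethylene cycloalkanones with acetonedicarboxylates and β-keto esters to ring-fused hydroxybenzoates. Ring A closes by a 6-(enolendo)-exo-trig aldol addition followed by E1cB dehydration. No stereocentre is created: C1 and C4 are carried over from carvone, and C1 becomes benzylic and configurationally fixed once the ring is aromatic. The regiochemistry (ester next to C5–H, benzyloxy next to C8a) follows from formyl-over-ketone electrophilicity and C-2-over-C-4 acidity in 14, and O-cyclisation to the 2-pyranone is reversible under ethoxide whereas aromatisation is not. The C1 methyl must stay trans to the C4 chain while the ring ketone is still enolisable, which is expected because the all-equatorial trans arrangement is the thermodynamic minimum of the keto intermediate, and a cis epimer would be a separable diastereomer of 16.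

Step 11
Reactants: 16 ethyl (1R,4S)-8-(benzyloxy)-4-[(2S,6R)-7-(benzyloxy)-6-methylheptan-2-yl]-7-hydroxy-1-methyl-1,2,3,4-tetrahydronaphthalene-6-carboxylate
Product: 17 (1R,4S)-8-(benzyloxy)-4-[(2S,6R)-7-(benzyloxy)-6-methylheptan-2-yl]-7-hydroxy-1-methyl-1,2,3,4-tetrahydronaphthalene-6-carboxylic acid
Conditions: KOH (6 equiv), EtOH/H2O 4:1 (degassed), 70 °C; 1 M HCl
Reagents that add atoms: potassium hydroxide (its oxygen becomes the carboxyl OH), [K+].[OH-]
Why: Alkaline ester hydrolysis (BAc2) of the salicylate, carried out while the C8 benzyl ether still prevents the ring from being an air-sensitive catechol under base; the benzylic C1 and C4 centres are not acidic.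

Step 12
Reactants: 17 (1R,4S)-8-(benzyloxy)-4-[(2S,6R)-7-(benzyloxy)-6-methylheptan-2-yl]-7-hydroxy-1-methyl-1,2,3,4-tetrahydronaphthalene-6-carboxylic acid
Product: 18 (1R,4S)-7,8-dihydroxy-4-[(2S,6R)-7-hydroxy-6-methylheptan-2-yl]-1-methyl-1,2,3,4-tetrahydronaphthalene-6-carboxylic acid (CNP0455284.1)
Conditions: H2 (1 atm), 10 % Pd/C, EtOAc/MeOH, 25 °C; filtration under argon
Reagents that add atoms: none
Why: Palladium-catalysed hydrogenolysis should cleave the aryl and the primary alkyl benzyl ether under neutral conditions, freeing the catechol and the primary alcohol in the last operation without touching any stereocentre.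

**Compound list**

1 | (R)-carvone, (5R)-2-methyl-5-(prop-1-en-2-yl)cyclohex-2-en-1-one | CC1=CC[C@H](CC1=O)C(C)=C | starting material
2 | (2R,5R)-2-methyl-5-(prop-1-en-2-yl)cyclohexan-1-one (trans-dihydrocarvone) | CC(=C)[C@@H]1CC[C@@H](C)C(=O)C1 | intermediate
3 | (1S,2R,5R)-2-methyl-5-(prop-1-en-2-yl)cyclohexan-1-ol (OH axial, cis to CH3) | CC(=C)[C@@H]1CC[C@@H](C)[C@@H](O)C1 | intermediate
4 | (1S,2R,5R)-5-(4-hydroxybut-1-en-2-yl)-2-methylcyclohexan-1-ol | OCCC(=C)[C@@H]1CC[C@@H](C)[C@@H](O)C1 | intermediate
5 | (1S,2R,5R)-5-[(2S)-4-hydroxybutan-2-yl]-2-methylcyclohexan-1-ol | OCC[C@H](C)[C@@H]1CC[C@@H](C)[C@@H](O)C1 | intermediate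
6 | (1S,2R,5R)-5-[(2S)-4-iodobutan-2-yl]-2-methylcyclohexan-1-ol | ICC[C@H](C)[C@@H]1CC[C@@H](C)[C@@H](O)C1 | intermediate
7 | (2S)-3-bromo-2-methylpropan-1-ol | BrC[C@@H](C)CO | starting material
8 | {[(2S)-3-bromo-2-methylpropoxy]methyl}benzene | BrC[C@@H](C)COCc1ccccc1 | intermediate
9 | [(2S)-3-(benzyloxy)-2-methylpropyl]magnesium bromide (not isolated) | Br[Mg]C[C@@H](C)COCc1ccccc1 | intermediate
10 | (1S,2R,5R)-5-[(2S,6R)-7-(benzyloxy)-6-methylheptan-2-yl]-2-methylcyclohexan-1-ol | C[C@@H](COCc1ccccc1)CCC[C@H](C)[C@@H]1CC[C@@H](C)[C@@H](O)C1 | intermediate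
11 | (2R,5R)-5-[(2S,6R)-7-(benzyloxy)-6-methylheptan-2-yl]-2-methylcyclohexan-1-one | C[C@@H](COCc1ccccc1)CCC[C@H](C)[C@@H]1CC[C@@H](C)C(=O)C1 | intermediate
12 | lithium (3S,6R)-3-[(2S,6R)-7-(benzyloxy)-6-methylheptan-2-yl]-6-methylcyclohex-1-en-1-olate (not isolated) | C[C@@H](COCc1ccccc1)CCC[C@H](C)[C@@H]1CC[C@@H](C)C(O[Li])=C1 | intermediate
13 | (2Z,3S,6R)-3-[(2S,6R)-7-(benzyloxy)-6-methylheptan-2-yl]-2-(hydroxymethylidene)-6-methylcyclohexan-1-one | C[C@@H](COCc1ccccc1)CCC[C@H](C)[C@@H]1CC[C@@H](C)C(=O)/C1=C\O | intermediate
14 | ethyl 4-(benzyloxy)-3-oxobutanoate | CCOC(=O)CC(=O)COCc1ccccc1 | starting material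
15 | ethyl 4-(benzyloxy)-2-{[(3R,6S)-6-[(2S,6R)-7-(benzyloxy)-6-methylheptan-2-yl]-3-methyl-2-oxocyclohexyl]methylidene}-3-oxobutanoate (Knoevenagel adduct; ring C1 and alkene geometry not fixed; not isolated) | C[C@@H](COCc1ccccc1)CCC[C@H](C)[C@@H]1CC[C@@H](C)C(=O)C1C=C(C(=O)OCC)C(=O)COCc1ccccc1 | intermediate
16 | ethyl (1R,4S)-8-(benzyloxy)-4-[(2S,6R)-7-(benzyloxy)-6-methylheptan-2-yl]-7-hydroxy-1-methyl-1,2,3,4-tetrahydronaphthalene-6-carboxylate | C[C@@H](COCc1ccccc1)CCC[C@H](C)[C@@H]1CC[C@@H](C)c2c1cc(C(=O)OCC)c(O)c2OCc1ccccc1 | intermediate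
17 | (1R,4S)-8-(benzyloxy)-4-[(2S,6R)-7-(benzyloxy)-6-methylheptan-2-yl]-7-hydroxy-1-methyl-1,2,3,4-tetrahydronaphthalene-6-carboxylic acid | C[C@@H](COCc1ccccc1)CCC[C@H](C)[C@@H]1CC[C@@H](C)c2c1cc(C(=O)O)c(O)c2OCc1ccccc1 | intermediate
18 | (1R,4S)-7,8-dihydroxy-4-[(2S,6R)-7-hydroxy-6-methylheptan-2-yl]-1-methyl-1,2,3,4-tetrahydronaphthalene-6-carboxylic acid | C[C@@H](CO)CCC[C@H](C)[C@@H]1CC[C@@H](C)c2c1cc(C(=O)O)c(O)c2O | target

**Count**

Total steps: 12. Longest linear sequence: 11 steps (1 → 2 → 3 → 4 → 5 → 6 → 10 → 11 → 13 → 16 → 17 → 18); step 6 is the single side-branch step.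

**Steps most likely to fail**

1. Step 10. The benzyloxy-bearing C8 is only singly activated and may close onto the hindered ring ketone too slowly. Retro-Claisen cleavage of the keto ester by ethoxide, or epimerisation of C1 through the ring enolate, could then gain ground. The fallback forms the same two bonds in the reverse order with a stronger nucleophile.
   - It sets out from 13: O-alkylation (2-iodopropane, K2CO3, acetone) would give the 2-(isopropoxymethylidene) ketone F1.
   - The lithium sodium dianion of 14 F2 (NaH, then n-BuLi, THF, 0 °C) should add through its γ-carbon to the ring carbonyl at −78 °C (1,2-addition to a vinylogous ester), forming C8–C8a in the tertiary carbinol F3.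
   - Aqueous acid (1 M HCl, THF) would ionise the carbinol and hydrolyse the enol ether with allylic transposition to the 2-formylcyclohexene.
   - Piperidinium acetate in EtOH at 50 °C then closes C5–C6 by intramolecular Knoevenagel condensation, and tautomerisation returns the route at 16.

2. Step 4. Facial selectivity may be poor because the ring looks nearly symmetric from the alkene, or the catalyst may first isomerise the terminal alkene to the trisubstituted one, which is reduced with the opposite sense. The fallback sets C1′ by a conjugate reduction of a trisubstituted enoate, where the two β-substituents (methyl versus ring) differ strongly.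
   - It sets out from 3: ozonolysis (O3, CH2Cl2/MeOH, −78 °C; Me2S) would give the methyl ketone F4.
   - Horner–Wadsworth–Emmons olefination (triethyl phosphonoacetate, NaH, THF) gives the (E)-enoate F5, the Z isomer being removed by chromatography.
   - Copper hydride-catalysed asymmetric conjugate reduction (Cu(OAc)2, chiral bisphosphine, PMHS, t-BuOH, toluene) gives the saturated ester F6 with C1′ set by the ligand.
   - LiAlH4 in THF reduces the ester and returns the route at 5; steps 3 and 4 are both bypassed.

3. Step 3. The aluminium alkoxide of the ring hydroxyl may trap formaldehyde as a hemiformal, or Lewis-acid-induced cation chemistry (Prins addition, alkene migration) may compete with the ene pathway. The fallback replaces the Lewis acid by an anionic C–C bond formation.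
   - It sets out from 3: deprotonation of the hydroxyl with n-BuLi followed by allylic metalation of the isopropenyl methyl group with n-BuLi/KOt-Bu (hexane/THF, −78 → 0 °C) would give the O-lithio allylpotassium species F7.
   - Trapping with dry paraformaldehyde and aqueous work-up returns the route at 4.

**Further compounds**

F1 | step 10 | (3S,6R)-3-[(2S,6R)-7-(benzyloxy)-6-methylheptan-2-yl]-6-methyl-2-[(propan-2-yloxy)methylidene]cyclohexan-1-one (alkene geometry open) | C[C@@H](COCc1ccccc1)CCC[C@H](C)[C@@H]1CC[C@@H](C)C(=O)C1=COC(C)C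
F2 | step 10 | lithium sodium dianion (dienediolate) of ethyl 4-(benzyloxy)-3-oxobutanoate | CCOC(O[Na])=CC(O[Li])=COCc1ccccc1
F3 | step 10 | ethyl 4-(benzyloxy)-4-{(3R,6S)-6-[(2S,6R)-7-(benzyloxy)-6-methylheptan-2-yl]-2-hydroxy-3-methyl-1-[(propan-2-yloxy)methylidene]cyclohexan-2-yl}-3-oxobutanoate (carbinol and C4 of the butanoate unassigned) | C[C@@H](COCc1ccccc1)CCC[C@H](C)[C@@H]1CC[C@@H](C)C(O)(C(OCc2ccccc2)C(=O)CC(=O)OCC)C1=COC(C)C
F4 | step 4 | 1-[(1R,3S,4R)-3-hydroxy-4-methylcyclohexyl]ethan-1-one | CC(=O)[C@@H]1CC[C@@H](C)[C@@H](O)C1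
F5 | step 4 | ethyl (2E)-3-[(1R,3S,4R)-3-hydroxy-4-methylcyclohexyl]but-2-enoate | CCOC(=O)/C=C(\C)[C@@H]1CC[C@@H](C)[C@@H](O)C1
F6 | step 4 | ethyl (3S)-3-[(1R,3S,4R)-3-hydroxy-4-methylcyclohexyl]butanoate | CCOC(=O)C[C@H](C)[C@@H]1CC[C@@H](C)[C@@H](O)C1
F7 | step 3 | O-lithio allylpotassium derivative of 3 (metalated at the isopropenyl methyl group) | [K]CC(=C)[C@@H]1CC[C@@H](C)[C@@H](O[Li])C1
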